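## Structural features

The target is a C25 terpenoid on a trans-fused decalin (rings A and B). Its equatorial C9 side chain has two methylenes, an E-trisubstituted alkene (C13=C14), a secondary allylic carbinol (C15) and a 4-methylbutenolide joined through its γ-carbon (C16). Ring A holds the quaternary C4 with an axial methyl and an equatorial hydroxymethyl (C18), next to the contiguous centres C5 (α-H), C10 (β-methyl) and C9 (α-H). Ring B adds an equatorial 6α-hydroxyl and the tertiary 8α-carbinol with an axial methyl. C15 and C16 are both S and threo to each other, five bonds from the nearest ring stereocentre, so the decalin cannot control them. The butenolide is the fragile part: base can epimerise C16 through the acidic γ-hydrogen or expel the allylic C15 oxygen. The tertiary C8 alcohol is β to C6 and C11, so carbonyl groups there invite retro-aldol cleavage or dehydration. The real difficulty is twofold: the C4–C5–C10–C9 array with two different one-carbon groups on C4, and the remote C15/C16 pair. The key step exploits that rings A and B with C4, C5, C10 and C9 map onto an all-E farnesyl chain, the equatorial C18 oxygen corresponding to the E-terminal carbon.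

## Logic of the disconnections

26 ⇒ 25. The three O–Si bonds (O6, O8, O18) are cut last. The free tetraol is revealed only at the end because the butenolide tolerates buffered fluoride but not base. The forward step must leave C16 and the allylic C15–O bond untouched.

25 ⇒ 21 + 23. The C15–C16 bond is cut. It joins the only two adjacent stereocentres outside the rings, and cutting it removes the whole lactone as a five-carbon nucleophile. 21 then has no side-chain stereocentre. The forward step must choose the Re face of the aldehyde and the threo mode under catalyst control. 23 goes back to commercial 22 by O-silylation.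

21 ⇒ 20 ⇒ 19. No skeletal bond is cut; C15 is taken back to the ester level, which is what the coupling delivers. The forward steps need a 1,2-selective hydride reduction and a mild allylic oxidation.

19 ⇒ 15 + 17. The sp3–sp2 bond C12–C13 is cut. The E geometry of C13=C14 is made beforehand in 17 and transferred with retention, which avoids an unselective olefination of a methyl ketone. The side chain shrinks to a vinyl group. The forward step needs anti-Markovnikov hydroboration of a hindered vinyl group. 17 goes back to commercial 16 by geometry-controlled enol sulfonylation.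

15 ⇒ 14 ⇒ 13 ⇒ 12. The C11=C12 bond is cut (methylenation), then C11 is returned to the alcohol level and the silyl groups are removed. The C11 aldehyde is allowed only while O8 is masked, since a β-hydroxy aldehyde would open ring B. The forward sequence must single out the primary position among three silyl ethers.

12 ⇒ 10 ⇒ 8. The C6–H and C7–H bonds made by reduction are cut, then the C7–O and C8–O bonds of the epoxide. An α,β-epoxy ketone places the oxygen on C8 electronically and on the α face sterically. The forward reduction must give the equatorial 6α-alcohol, which hydride reagents would not.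

8 ⇒ 7. The C6=O bond is cut back to an allylic methylene. The ring alkene of 7 is the only handle near C6, so the oxidation must prefer C6 over the C9 methine and the C8 methyl.

7 ⇒ 6 ⇒ 5. A C3–O bond is added back. The 3-hydroxyl is the trace of the epoxide initiation and is removed by radical deoxygenation, which does not disturb the alkene or the esters.

5 ⇒ 4. The C4–C5 and C9–C10 bonds are cut, opening both rings to an acyclic epoxy triene. Four stereocentres and two rings are traded for one epoxide and two E alkenes. The forward step must open the epoxide at its tertiary carbon with inversion, close both rings through chairs and end by losing H7.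

4 ⇒ 3 ⇒ 2 ⇒ 1. The O–Si bond, the two epoxide C–O bonds and the C12–O bond are cut in turn. Absolute configuration then rests on one reagent-controlled epoxidation of an E allylic alcohol made by selective oxidation of the E-methyl of commercial 1.

## Other disconnections considered

Alternative 1: The cut is the C18–O bond, traced back to a C18–H bond of a chiral-pool labdane. Larixol A1 already has rings A and B with C5, C9, C10 and the 6α-oxygen. After side-chain degradation to a ketal and oxygenation of C8, the 6α-O-diethylhydrosilyl ether A2 would close to the oxasilinane A3 by Rh(Xantphos)Cl-catalysed dehydrogenative silylation of the equatorial C4 methyl. Oxidation of the C–Si bond would then give the 18-alcohol.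
- In its favour: no ring is built, the 6α-oxygen is present and directs the C–H step, no C–H bond γ to O6 competes, and only the 4α methyl lies near the equatorial tether.
- Against it: it depends on the supply of a larch diterpene, the silylation must work on a congested substrate, and the side chain must be rebuilt from a methyl ketone with its E/Z problem.
- Comparison: on structure it is better at C6 (the chosen plan needs four steps and a delicate reduction there) and equal at C5, C9 and C10. On mechanism the chosen cascade fixes C4 stereospecifically from alkene geometry, whereas A3 relies on site selectivity between two methyl groups. On step economy the alternative is likely shorter for the decalin, a point in its favour; the chosen plan is independent of a natural isolate.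

Alternative 2: The cut is the C7–C8 bond, with ring B contracted to a five-membered ring. The 9-hydroxy-9-acetyl hydrindene A4 would undergo a base-mediated α-ketol rearrangement in which allylic C7 migrates from C9 to the acetyl carbon. This gives the ring-expanded 8α-hydroxy-8β-methyl 9-ketone A5.
- In its favour: the tertiary C8 carbinol is made directly with its oxygen, the 1,2-shift is stereospecific, the C9 ketone is a handle for the side chain, and the C5=C6 alkene is a handle for 5α-H and 6α-OH by hydroboration.
- Against it: A4, with quaternary C4 and C10, must itself be made enantioselectively; the rearrangement is an equilibrium in which C10 could also migrate; C9 must be set afterwards.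
- Comparison: on structure it is better at C8 (one step against three) and possibly at C6. On mechanism it equals the chosen plan in stereospecificity but makes one ring and one centre where the cascade makes two rings and four. On step economy the chosen plan is shorter, since its substrate comes from an acyclic commodity in three steps.

Key step: step 4

Assumptions and conventions (one line each):
- Locants: labdane-type numbering for the decalin (C11 on C9; C18 is the 4α one-carbon substituent; the methyls on C4, C8 and C10 are β); the side chain is C11–C16 (C15 carbinol, C16 lactone CH); open-chain compounds carry farnesyl locants.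
- Stereochemical check: backside opening of the (10S,11S)-epoxide puts the oxygen 3β and the former E-carbon equatorial (4α); the ring stereochemistry needs no correction.
- Design change: the C12 oxygen carries an aryl-free triisopropylsilyl ether, because an arylsilyl ether would not survive the dissolving-metal reduction of step 9.
- The (R)-BINOL/Ti(OiPr)4 catalyst is assumed to direct the silyloxyfuran to the Re face of the enal; if a model enal shows the opposite sense, (S)-BINOL is used.
- 1, 16 and 22 are taken to be commercial.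

## Route

Step 1
Reactants: 1 (2E,6E)-farnesyl acetate
Product: 2 (2E,6E,10E)-12-hydroxyfarnesyl acetate
Conditions: SeO2 (cat.), t-BuOOH, salicylic acid (cat.), CH2Cl2, 0 °C to rt
Reagents that add atoms: tert-butyl hydroperoxide CC(C)(C)OO (oxygen relayed through SeO2, O=[Se]=O)
Why: Catalytic SeO2 allylic hydroxylation (ene reaction then [2,3]-shift) attacks the most electron-rich trisubstituted alkene at its gem-dimethyl end and prefers the E-methyl; the alkene next to the acetate is deactivated. The reaction is stopped before over-oxidation to the enal matters and unreacted 1 is recycled.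

Step 2
Reactants: 2 (2E,6E,10E)-12-hydroxyfarnesyl acetate
Product: 3 (2E,6E,10S,11S)-10,11-epoxy-12-hydroxyfarnesyl acetate
Conditions: Ti(OiPr)4 (cat.), L-(+)-diisopropyl tartrate (cat.), t-BuOOH, 4 Å MS, CH2Cl2, −20 °C
Reagents that add atoms: tert-butyl hydroperoxide CC(C)(C)OO
Why: Sharpless asymmetric epoxidation of an E-2-methyl allylic alcohol; the L-(+)-tartrate catalyst gives the (2S,3S)-epoxy alcohol, here 10S,11S. Only the alkene with the free allylic hydroxyl reacts.

Step 3
Reactants: 3 (2E,6E,10S,11S)-10,11-epoxy-12-hydroxyfarnesyl acetate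
Product: 4 (2E,6E,10S,11S)-10,11-epoxy-12-(triisopropylsilyloxy)farnesyl acetate
Conditions: i-Pr3SiCl, imidazole, DMAP (cat.), DMF, rt
Reagents that add atoms: chlorotriisopropylsilane CC(C)[Si](Cl)(C(C)C)C(C)C
Why: Standard silylation of a primary alcohol under mildly basic conditions that leave the epoxide and acetate alone. The bulky, weakly basic silyl ether keeps the oxygen from chelating the Lewis acid in step 4.

Step 4
Reactants: 4 (2E,6E,10S,11S)-10,11-epoxy-12-(triisopropylsilyloxy)farnesyl acetate
Product: 5 3β-hydroxy-18-(triisopropylsilyloxy)drim-7-en-11-yl acetate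
Conditions: MeAlCl2 (1.5 equiv), CH2Cl2, −78 °C; aq. NaHCO3
Reagents that add atoms: none
Why: MeAlCl2 binds the epoxide oxygen, the C5=C10 alkene opens the epoxide at its tertiary carbon from the backside (C4 inverted, C3 retained), the C10 cation is captured by the C8=C9 alkene, and the C8 cation loses H7 to leave the C7=C8 alkene, the methyl on aluminium taking the proton as methane. The closest known reaction type is the Lewis acid-promoted epoxy-polyene cyclisation of 2,3-epoxy polyprenyl esters. Ring A closes 6-endo through a chair with the new C4–C5 bond anti to the C4–O bond, and ring B closes 6-endo through a second chair fused trans to the first. C3 keeps the epoxide configuration (3β-OH equatorial); at C4 the group trans to the chain in the epoxide (CH2OSi, the former E-methyl) becomes equatorial and the cis methyl axial; C5 and C10 follow from anti addition across the 6E alkene (5α-H, 10β-CH3); C9 follows from the 2E geometry and the chair (C11 equatorial, 9α-H). The step needs opening at the tertiary carbon (Markovnikov bias, only slightly offset by the silyloxymethyl group), completion of both closures (low temperature and a non-protic Lewis acid), and endocyclic proton loss (axial H7 aligned with the empty orbital at C8). The electron-poor acetate-bearing alkene secures the last two only in part, so exocyclic alkene and interrupted products are the expected by-products.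

Step 5
Reactants: 5 3β-hydroxy-18-(triisopropylsilyloxy)drim-7-en-11-yl acetate
Product: 6 3β-(phenoxythiocarbonyloxy)-18-(triisopropylsilyloxy)drim-7-en-11-yl acetate
Conditions: PhOC(S)Cl, pyridine, DMAP (cat.), CH2Cl2, 0 °C to rt
Reagents that add atoms: O-phenyl chlorothioformate S=C(Cl)Oc1ccccc1
Why: Acylation of the equatorial secondary alcohol to the aryl thionocarbonate under neutral conditions, so the primary acetate neither migrates nor cleaves as it might under xanthate formation.

Step 6
Reactants: 6 3β-(phenoxythiocarbonyloxy)-18-(triisopropylsilyloxy)drim-7-en-11-yl acetate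
Product: 7 18-(triisopropylsilyloxy)drim-7-en-11-yl acetate
Conditions: Bu3SnH, AIBN (cat.), toluene, 100 °C
Reagents that add atoms: none
Why: Barton–McCombie deoxygenation; the secondary C3 radical is reduced by the stannane faster than it can reach the distant alkene. No stereocentre is touched.

Step 7
Reactants: 7 18-(triisopropylsilyloxy)drim-7-en-11-yl acetate
Product: 8 6-oxo-18-(triisopropylsilyloxy)drim-7-en-11-yl acetate
Conditions: CrO3, 3,5-dimethylpyrazole, CH2Cl2, −20 °C
Reagents that add atoms: chromium trioxide O=[Cr](=O)=O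
Why: Allylic oxidation by the hexavalent chromium–pyrazole complex, as used for ring methylenes next to trisubstituted cycloalkenes; of the allylic positions only the C6 methylene can become a conjugated ketone without moving the alkene. The hindered C9 methine and the C8 methyl react more slowly.

Step 8
Reactants: 8 6-oxo-18-(triisopropylsilyloxy)drim-7-en-11-yl acetate
Product: 10 7α,8α-epoxy-11-hydroxy-18-(triisopropylsilyloxy)driman-6-one, via the epoxy ketone acetate 9 (not isolated)
Conditions: 30% aq. H2O2, NaOH, MeOH, 0 °C to rt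
Reagents that add atoms: hydrogen peroxide OO
Why: Weitz–Scheffer epoxidation of a β,β-disubstituted enone; hydroperoxide adds to C8 from the α face, anti to the axial C10 methyl, and closes to the 7α,8α-epoxide, which sets C8. The same base cleaves the primary acetate, wanted here because C11 is elaborated next and the ester would not survive step 9.

Step 9
Reactants: 10 7α,8α-epoxy-11-hydroxy-18-(triisopropylsilyloxy)driman-6-one
Product: 12 18-(triisopropylsilyloxy)drimane-6α,8α,11-triol, via the hydroxy ketone 11 (not isolated)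
Conditions: Li, NH3(l)/THF, −78 °C; then MeOH, −78 to −33 °C; aq. NH4Cl
Reagents that add atoms: none
Why: Two dissolving-metal reductions in one flask: the ketyl of the α,β-epoxy ketone expels the C7–O bond to give the enolate of 11, which methanol protonates and lithium reduces again. Protonation at C6 under thermodynamic control gives the equatorial 6α-alcohol, because the axial 6β position is flanked by the syn-axial methyls on C4 and C10. C8 keeps the epoxide configuration and the alkyl silyl ether is inert.

Step 10
Reactants: 12 18-(triisopropylsilyloxy)drimane-6α,8α,11-triol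
Product: 13 6α,8α,11-tris(triethylsilyloxy)-18-(triisopropylsilyloxy)drimane
Conditions: Et3SiOTf, 2,6-lutidine, CH2Cl2, −78 to 0 °C
Reagents that add atoms: triethylsilyl trifluoromethanesulfonate CC[Si](CC)(CC)OS(=O)(=O)C(F)(F)F
Why: Exhaustive silylation; the silyl triflate is reactive enough for the tertiary 8α-hydroxyl. Masking O8 prevents retro-aldol chemistry once C11 becomes an aldehyde.

Step 11
Reactants: 13 6α,8α,11-tris(triethylsilyloxy)-18-(triisopropylsilyloxy)drimane
Product: 14 6α,8α-bis(triethylsilyloxy)-18-(triisopropylsilyloxy)driman-11-al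
Conditions: (COCl)2, DMSO, CH2Cl2, −78 to −40 °C; then Et3N, −78 °C to rt
Reagents that add atoms: none
Why: Swern oxidation in which the chlorosulfonium reagent cleaves a primary triethylsilyl ether and oxidises it in the same flask, while secondary and tertiary silyl ethers stay. The aldehyde is never exposed next to a free C8 hydroxyl, and C9 keeps its equatorial substituent.

Step 12
Reactants: 14 6α,8α-bis(triethylsilyloxy)-18-(triisopropylsilyloxy)driman-11-al
Product: 15 6α,8α-bis(triethylsilyloxy)-18-(triisopropylsilyloxy)-11-methylidenedrimane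
Conditions: Ph3PCH3Br, KOtBu, THF, 0 °C to rt
Reagents that add atoms: methyltriphenylphosphonium bromide C[P+](c1ccccc1)(c1ccccc1)c1ccccc1.[Br-]
Why: Wittig methylenation; the unstabilised ylide adds to the aldehyde faster than it removes the hindered axial C9 hydrogen. Any enolisation would return to the more stable equatorial aldehyde.

Step 13
Reactants: 16 ethyl acetoacetate
Product: 17 ethyl (2E)-3-(trifluoromethylsulfonyloxy)but-2-enoate
Conditions: Tf2O, aq. Me4NOH, toluene, 5 °C to rt
Reagents that add atoms: trifluoromethanesulfonic anhydride O=S(=O)(OS(=O)(=O)C(F)(F)F)C(F)(F)F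
Why: O-sulfonylation of the β-keto ester enolate; with the non-chelating tetramethylammonium cation the enolate oxygens lie apart, so the triflate ends trans to the ester. This geometry becomes the 13E alkene.

Step 14
Reactants: 15 6α,8α-bis(triethylsilyloxy)-18-(triisopropylsilyloxy)-11-methylidenedrimane; 17 ethyl (2E)-3-(trifluoromethylsulfonyloxy)but-2-enoate
Product: 19 ethyl (2E)-4-[6α,8α-bis(triethylsilyloxy)-18-(triisopropylsilyloxy)driman-11-yl]-3-methylbut-2-enoate, via the alkylborane 18 (not isolated)
Conditions: 9-BBN, THF, 0 °C to rt; then 17, Pd(dppf)Cl2 (cat.), AsPh3 (cat.), aq. K3PO4, DMF, rt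
Reagents that add atoms: none
Why: Anti-Markovnikov hydroboration of the only alkene puts boron on C12, and B-alkyl Suzuki–Miyaura coupling with the enol triflate forms C12–C13. Oxidative addition to zerovalent palladium and reductive elimination both retain alkene geometry, so the alkene is E.

Step 15
Reactants: 19 ethyl (2E)-4-[6α,8α-bis(triethylsilyloxy)-18-(triisopropylsilyloxy)driman-11-yl]-3-methylbut-2-enoate
Product: 20 (2E)-4-[6α,8α-bis(triethylsilyloxy)-18-(triisopropylsilyloxy)driman-11-yl]-3-methylbut-2-en-1-ol
Conditions: i-Bu2AlH, CH2Cl2, −78 °C; aq. sodium potassium tartrate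
Reagents that add atoms: none
Why: 1,2-Reduction of an α,β-unsaturated ester to the allylic alcohol; the aluminium hydride does not add in conjugate fashion and silyl ethers are inert.

Step 16
Reactants: 20 (2E)-4-[6α,8α-bis(triethylsilyloxy)-18-(triisopropylsilyloxy)driman-11-yl]-3-methylbut-2-en-1-ol
Product: 21 (2E)-4-[6α,8α-bis(triethylsilyloxy)-18-(triisopropylsilyloxy)driman-11-yl]-3-methylbut-2-enal
Conditions: MnO2, CH2Cl2, rt
Reagents that add atoms: none
Why: Selective oxidation of an allylic alcohol on MnO2 under neutral conditions, which keeps the E geometry of the β,β-disubstituted enal.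

Step 17
Reactants: 22 4-methylfuran-2(5H)-one
Product: 23 4-methyl-2-(trimethylsilyloxy)furan
Conditions: Me3SiOTf, Et3N, Et2O, 0 °C
Reagents that add atoms: trimethylsilyl trifluoromethanesulfonate C[Si](C)(C)OS(=O)(=O)C(F)(F)F
Why: γ-Deprotonation of the butenolide and O-silylation give the aromatic 2-silyloxyfuran, a stable, distillable dienolate equivalent.

Step 18
Reactants: 21 (2E)-4-[6α,8α-bis(triethylsilyloxy)-18-(triisopropylsilyloxy)driman-11-yl]-3-methylbut-2-enal; 23 4-methyl-2-(trimethylsilyloxy)furan
Product: 25 (5S)-5-[(1S,2E)-4-[6α,8α-bis(triethylsilyloxy)-18-(triisopropylsilyloxy)driman-11-yl]-1-hydroxy-3-methylbut-2-enyl]-4-methylfuran-2(5H)-one, via the trimethylsilyl ether 24 (not isolated)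
Conditions: Ti(OiPr)4 (20 mol %), (R)-BINOL (20 mol %), 4 Å MS, Et2O, −20 °C; then aq. citric acid, THF, 0 °C
Reagents that add atoms: none
Why: Catalytic enantioselective vinylogous Mukaiyama aldol addition of a 2-silyloxyfuran; C5 of 23 adds 1,2 to the enal, whose β-carbon is fully substituted. The BINOL–titanium Lewis acid selects the Re face of the aldehyde (15S) and the open transition state favours the threo adduct (16S). The ring stereocentres are too remote to interfere, so control rests on the catalyst.

Step 19
Reactants: 25 (5S)-5-[(1S,2E)-4-[6α,8α-bis(triethylsilyloxy)-18-(triisopropylsilyloxy)driman-11-yl]-1-hydroxy-3-methylbut-2-enyl]-4-methylfuran-2(5H)-one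
Product: 26 (5S)-5-[(1S,2E)-1-hydroxy-3-methyl-4-(6α,8α,18-trihydroxydriman-11-yl)but-2-enyl]-4-methylfuran-2(5H)-one (CNP0255788.1)
Conditions: HF·pyridine, pyridine, THF, 0 °C to rt
Reagents that add atoms: none
Why: Fluoride-mediated cleavage of the two triethylsilyl ethers and the primary triisopropylsilyl ether in a buffered, non-basic medium. The butenolide γ-centre and the allylic C15 alcohol are not exposed to base, so no stereocentre is at risk.

## Compound list

1 | (2E,6E)-farnesyl acetate | CC(=O)OC/C=C(\C)CC/C=C(\C)CCC=C(C)C | starting material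
2 | (2E,6E,10E)-12-hydroxyfarnesyl acetate | CC(=O)OC/C=C(\C)CC/C=C(\C)CC/C=C(\C)CO | intermediate
3 | (2E,6E,10S,11S)-10,11-epoxy-12-hydroxyfarnesyl acetate | CC(=O)OC/C=C(\C)CC/C=C(\C)CC[C@@H]1O[C@@]1(C)CO | intermediate
4 | (2E,6E,10S,11S)-10,11-epoxy-12-(triisopropylsilyloxy)farnesyl acetate | CC(=O)OC/C=C(\C)CC/C=C(\C)CC[C@@H]1O[C@@]1(C)CO[Si](C(C)C)(C(C)C)C(C)C | intermediate
5 | 3β-hydroxy-18-(triisopropylsilyloxy)drim-7-en-11-yl acetate (4α-CH2OSi, 4β-CH3, 5α-H, 9α-H, 10β-CH3) | CC(=O)OC[C@@H]1[C@@]2(C)CC[C@H](O)[C@@](C)(CO[Si](C(C)C)(C(C)C)C(C)C)[C@@H]2CC=C1C | intermediate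
6 | 3β-(phenoxythiocarbonyloxy)-18-(triisopropylsilyloxy)drim-7-en-11-yl acetate | CC(=O)OC[C@@H]1[C@@]2(C)CC[C@H](OC(=S)Oc3ccccc3)[C@@](C)(CO[Si](C(C)C)(C(C)C)C(C)C)[C@@H]2CC=C1C | intermediate
7 | 18-(triisopropylsilyloxy)drim-7-en-11-yl acetate | CC(=O)OC[C@@H]1[C@@]2(C)CCC[C@@](C)(CO[Si](C(C)C)(C(C)C)C(C)C)[C@@H]2CC=C1C | intermediate
8 | 6-oxo-18-(triisopropylsilyloxy)drim-7-en-11-yl acetate | CC(=O)OC[C@@H]1[C@@]2(C)CCC[C@@](C)(CO[Si](C(C)C)(C(C)C)C(C)C)[C@@H]2C(=O)C=C1C | intermediate
9 | 7α,8α-epoxy-6-oxo-18-(triisopropylsilyloxy)driman-11-yl acetate | CC(=O)OC[C@@H]1[C@@]2(C)CCC[C@@](C)(CO[Si](C(C)C)(C(C)C)C(C)C)[C@@H]2C(=O)[C@H]3O[C@]31C | intermediate (not isolated)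
10 | 7α,8α-epoxy-11-hydroxy-18-(triisopropylsilyloxy)driman-6-one | OC[C@@H]1[C@@]2(C)CCC[C@@](C)(CO[Si](C(C)C)(C(C)C)C(C)C)[C@@H]2C(=O)[C@H]3O[C@]31C | intermediate
11 | 8α,11-dihydroxy-18-(triisopropylsilyloxy)driman-6-one | OC[C@@H]1[C@@]2(C)CCC[C@@](C)(CO[Si](C(C)C)(C(C)C)C(C)C)[C@@H]2C(=O)C[C@@]1(C)O | intermediate (not isolated)
12 | 18-(triisopropylsilyloxy)drimane-6α,8α,11-triol | OC[C@@H]1[C@@]2(C)CCC[C@@](C)(CO[Si](C(C)C)(C(C)C)C(C)C)[C@@H]2[C@@H](O)C[C@@]1(C)O | intermediate
13 | 6α,8α,11-tris(triethylsilyloxy)-18-(triisopropylsilyloxy)drimane | CC[Si](CC)(CC)OC[C@@H]1[C@@]2(C)CCC[C@@](C)(CO[Si](C(C)C)(C(C)C)C(C)C)[C@@H]2[C@@H](O[Si](CC)(CC)CC)C[C@@]1(C)O[Si](CC)(CC)CC | intermediate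
14 | 6α,8α-bis(triethylsilyloxy)-18-(triisopropylsilyloxy)driman-11-al | O=C[C@@H]1[C@@]2(C)CCC[C@@](C)(CO[Si](C(C)C)(C(C)C)C(C)C)[C@@H]2[C@@H](O[Si](CC)(CC)CC)C[C@@]1(C)O[Si](CC)(CC)CC | intermediate
15 | 6α,8α-bis(triethylsilyloxy)-18-(triisopropylsilyloxy)-11-methylidenedrimane (9β-vinyl) | C=C[C@@H]1[C@@]2(C)CCC[C@@](C)(CO[Si](C(C)C)(C(C)C)C(C)C)[C@@H]2[C@@H](O[Si](CC)(CC)CC)C[C@@]1(C)O[Si](CC)(CC)CC | intermediate
16 | ethyl acetoacetate | CCOC(=O)CC(C)=O | starting material
17 | ethyl (2E)-3-(trifluoromethylsulfonyloxy)but-2-enoate | CCOC(=O)/C=C(\C)OS(=O)(=O)C(F)(F)F | intermediate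
18 | 9-{[6α,8α-bis(triethylsilyloxy)-18-(triisopropylsilyloxy)driman-11-yl]methyl}-9-borabicyclo[3.3.1]nonane | C1CCC2CCCC1B2CC[C@@H]1[C@@]2(C)CCC[C@@](C)(CO[Si](C(C)C)(C(C)C)C(C)C)[C@@H]2[C@@H](O[Si](CC)(CC)CC)C[C@@]1(C)O[Si](CC)(CC)CC | intermediate (not isolated)
19 | ethyl (2E)-4-[6α,8α-bis(triethylsilyloxy)-18-(triisopropylsilyloxy)driman-11-yl]-3-methylbut-2-enoate | CCOC(=O)/C=C(\C)CC[C@@H]1[C@@]2(C)CCC[C@@](C)(CO[Si](C(C)C)(C(C)C)C(C)C)[C@@H]2[C@@H](O[Si](CC)(CC)CC)C[C@@]1(C)O[Si](CC)(CC)CC | intermediate
20 | (2E)-4-[6α,8α-bis(triethylsilyloxy)-18-(triisopropylsilyloxy)driman-11-yl]-3-methylbut-2-en-1-ol | OC/C=C(\C)CC[C@@H]1[C@@]2(C)CCC[C@@](C)(CO[Si](C(C)C)(C(C)C)C(C)C)[C@@H]2[C@@H](O[Si](CC)(CC)CC)C[C@@]1(C)O[Si](CC)(CC)CC | intermediate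
21 | (2E)-4-[6α,8α-bis(triethylsilyloxy)-18-(triisopropylsilyloxy)driman-11-yl]-3-methylbut-2-enal | O=C/C=C(\C)CC[C@@H]1[C@@]2(C)CCC[C@@](C)(CO[Si](C(C)C)(C(C)C)C(C)C)[C@@H]2[C@@H](O[Si](CC)(CC)CC)C[C@@]1(C)O[Si](CC)(CC)CC | intermediate
22 | 4-methylfuran-2(5H)-one | CC1=CC(=O)OC1 | starting material
23 | 4-methyl-2-(trimethylsilyloxy)furan | Cc1coc(O[Si](C)(C)C)c1 | intermediate
24 | 15-O-trimethylsilyl ether of 25 | CC1=CC(=O)O[C@@H]1[C@@H](O[Si](C)(C)C)/C=C(\C)CC[C@@H]1[C@@]2(C)CCC[C@@](C)(CO[Si](C(C)C)(C(C)C)C(C)C)[C@@H]2[C@@H](O[Si](CC)(CC)CC)C[C@@]1(C)O[Si](CC)(CC)CC | intermediate (not isolated)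
25 | (5S)-5-[(1S,2E)-4-[6α,8α-bis(triethylsilyloxy)-18-(triisopropylsilyloxy)driman-11-yl]-1-hydroxy-3-methylbut-2-enyl]-4-methylfuran-2(5H)-one | CC1=CC(=O)O[C@@H]1[C@@H](O)/C=C(\C)CC[C@@H]1[C@@]2(C)CCC[C@@](C)(CO[Si](C(C)C)(C(C)C)C(C)C)[C@@H]2[C@@H](O[Si](CC)(CC)CC)C[C@@]1(C)O[Si](CC)(CC)CC | intermediate
26 | (5S)-5-[(1S,2E)-1-hydroxy-3-methyl-4-(6α,8α,18-trihydroxydriman-11-yl)but-2-enyl]-4-methylfuran-2(5H)-one (CNP0255788.1) | CC1=CC(=O)O[C@@H]1[C@@H](O)/C=C(\C)CC[C@@H]1[C@@]2(C)CCC[C@@](C)(CO)[C@@H]2[C@@H](O)C[C@@]1(C)O | target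

## Step count and least certain steps

Total: 19 steps. Longest linear sequence: 17 steps (steps 1–12, 14–16, 18 and 19); steps 13 and 17 prepare the two small partners.

Step 4 (key step). The cascade may stop after ring A, because the acetate-bearing alkene is a weak nucleophile, and the final proton loss may not be regioselective. Lewis-acid rearrangement of the epoxide to a carbonyl compound is a further drain. Fallback, from 4 to 5, by building the rings in two stages: the cyclisation is deliberately stopped after the first ring (Me2AlCl, CH2Cl2, −78 °C, short contact) to give the monocyclic exo-methylene alcohol F1, in which C3, C4 and C5 are already set. The second ring is then closed by a separate proton-initiated cyclisation (SnCl4, CF3CO2H, CH2Cl2, −78 °C) through the same chair, which returns to 5.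

Step 18. Facial discrimination at the aldehyde may be poor, since the ring stereocentres are too far to help, and the methyl next to the reacting furan carbon may erode the threo preference. Fallback, from 21 to 26, with auxiliary control and known reactions:
- Evans syn-aldol reaction of 21 with the dibutylboron enolate of (R)-4-benzyl-3-[(4-methoxybenzyloxy)acetyl]-1,3-oxazolidin-2-one (n-Bu2BOTf, Et3N, CH2Cl2, −78 to 0 °C) gives the syn glycolate adduct F7. The auxiliary fixes C15 (S) and C16 in the threo relationship of 26.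
- Silylation (Et3SiOTf, 2,6-lutidine) gives the 15-O-triethylsilyl imide F8.
- AlMe3/MeONHMe·HCl gives the N-methoxy-N-methylamide F9, and MeMgBr gives the methyl ketone F10.
- DDQ (CH2Cl2, pH 7 buffer) removes the 4-methoxybenzyl group to give the α-hydroxy ketone F11.
- Ph3P=C=C=O (toluene, 80 °C) acylates the C16 hydroxyl and closes the ring by intramolecular Wittig reaction to the 15-O-triethylsilyl butenolide F12.
- The conditions of step 19 then give 26.

Step 9. Protonation at C6 may occur from the wrong face and give the axial alcohol, and the β-alkoxy ketone stage may undergo retro-aldol opening of ring B in the basic medium. Fallback, from 10 to 13, replacing the thermodynamic reduction by hydride reduction plus catalytic epimerisation: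
- The epoxide alone is opened with SmI2 (THF/MeOH, −78 °C) and 11 is isolated.
- NaBH4 attacks from the α face and gives the axial alcohol, 18-(triisopropylsilyloxy)drimane-6β,8α,11-triol F2.
- The primary hydroxyl is capped (Et3SiCl, imidazole) to give the 11-triethylsilyl ether F3.
- The hydrogen-transfer catalyst Ru2(CO)4(μ-H)(C4Ph4COHOCC4Ph4) in toluene at 100 °C equilibrates C6 through the ketone toward the equatorial 6α-alcohol F4.
- Silylation under the conditions of step 10 returns to 13.

Step 14. Hydroboration of the vinyl group between two fully substituted carbons may be slow, and the alkylborane may lose boron by protonolysis or β-hydride elimination before transmetallation. Fallback, from 14 to 19, without boron: Wittig reaction of 14 with 1-(triphenylphosphoranylidene)propan-2-one gives the E-enone F5. Hydrogenation (H2, Pd/C, EtOAc) gives the methyl ketone F6. Horner–Wadsworth–Emmons olefination (triethyl phosphonoacetate, NaH, THF) gives 19 after removal of the minor Z isomer.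

## Further compounds

F1 | step 4 | (2E)-5-[3-hydroxy-2-methyl-6-methylidene-2-(triisopropylsilyloxymethyl)cyclohexyl]-3-methylpent-2-enyl acetate, ring centres as C3, C4 and C5 of 5 | CC(=O)OC/C=C(\C)CC[C@@H]1C(=C)CC[C@H](O)[C@@]1(C)CO[Si](C(C)C)(C(C)C)C(C)C
F2 | step 9 | 18-(triisopropylsilyloxy)drimane-6β,8α,11-triol | OC[C@@H]1[C@@]2(C)CCC[C@@](C)(CO[Si](C(C)C)(C(C)C)C(C)C)[C@@H]2[C@H](O)C[C@@]1(C)O
F3 | step 9 | 11-(triethylsilyloxy)-18-(triisopropylsilyloxy)drimane-6β,8α-diol | CC[Si](CC)(CC)OC[C@@H]1[C@@]2(C)CCC[C@@](C)(CO[Si](C(C)C)(C(C)C)C(C)C)[C@@H]2[C@H](O)C[C@@]1(C)O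
F4 | step 9 | 11-(triethylsilyloxy)-18-(triisopropylsilyloxy)drimane-6α,8α-diol | CC[Si](CC)(CC)OC[C@@H]1[C@@]2(C)CCC[C@@](C)(CO[Si](C(C)C)(C(C)C)C(C)C)[C@@H]2[C@@H](O)C[C@@]1(C)O
F5 | step 14 | (1E)-1-[6α,8α-bis(triethylsilyloxy)-18-(triisopropylsilyloxy)driman-11-ylidene]propan-2-one | CC(=O)/C=C/[C@@H]1[C@@]2(C)CCC[C@@](C)(CO[Si](C(C)C)(C(C)C)C(C)C)[C@@H]2[C@@H](O[Si](CC)(CC)CC)C[C@@]1(C)O[Si](CC)(CC)CC
F6 | step 14 | 1-[6α,8α-bis(triethylsilyloxy)-18-(triisopropylsilyloxy)driman-11-yl]propan-2-one | CC(=O)CC[C@@H]1[C@@]2(C)CCC[C@@](C)(CO[Si](C(C)C)(C(C)C)C(C)C)[C@@H]2[C@@H](O[Si](CC)(CC)CC)C[C@@]1(C)O[Si](CC)(CC)CC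
F7 | step 18 | (R)-4-benzyl-3-[(2R,3S,4E)-6-[6α,8α-bis(triethylsilyloxy)-18-(triisopropylsilyloxy)driman-11-yl]-3-hydroxy-2-(4-methoxybenzyloxy)-5-methylhex-4-enoyl]-1,3-oxazolidin-2-one | COc1ccc(CO[C@@H](C(=O)N2[C@H](Cc3ccccc3)COC2=O)[C@@H](O)/C=C(\C)CC[C@@H]2[C@@]3(C)CCC[C@@](C)(CO[Si](C(C)C)(C(C)C)C(C)C)[C@@H]3[C@@H](O[Si](CC)(CC)CC)C[C@@]2(C)O[Si](CC)(CC)CC)cc1
F8 | step 18 | 3-O-triethylsilyl ether of F7 | COc1ccc(CO[C@@H](C(=O)N2[C@H](Cc3ccccc3)COC2=O)[C@@H](O[Si](CC)(CC)CC)/C=C(\C)CC[C@@H]2[C@@]3(C)CCC[C@@](C)(CO[Si](C(C)C)(C(C)C)C(C)C)[C@@H]3[C@@H](O[Si](CC)(CC)CC)C[C@@]2(C)O[Si](CC)(CC)CC)cc1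
F9 | step 18 | (2R,3S,4E)-6-[6α,8α-bis(triethylsilyloxy)-18-(triisopropylsilyloxy)driman-11-yl]-N-methoxy-2-(4-methoxybenzyloxy)-N,5-dimethyl-3-(triethylsilyloxy)hex-4-enamide | COc1ccc(CO[C@@H](C(=O)N(C)OC)[C@@H](O[Si](CC)(CC)CC)/C=C(\C)CC[C@@H]2[C@@]3(C)CCC[C@@](C)(CO[Si](C(C)C)(C(C)C)C(C)C)[C@@H]3[C@@H](O[Si](CC)(CC)CC)C[C@@]2(C)O[Si](CC)(CC)CC)cc1
F10 | step 18 | (3R,4S,5E)-7-[6α,8α-bis(triethylsilyloxy)-18-(triisopropylsilyloxy)driman-11-yl]-3-(4-methoxybenzyloxy)-6-methyl-4-(triethylsilyloxy)hept-5-en-2-one | COc1ccc(CO[C@@H](C(C)=O)[C@@H](O[Si](CC)(CC)CC)/C=C(\C)CC[C@@H]2[C@@]3(C)CCC[C@@](C)(CO[Si](C(C)C)(C(C)C)C(C)C)[C@@H]3[C@@H](O[Si](CC)(CC)CC)C[C@@]2(C)O[Si](CC)(CC)CC)cc1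
F11 | step 18 | (3R,4S,5E)-7-[6α,8α-bis(triethylsilyloxy)-18-(triisopropylsilyloxy)driman-11-yl]-3-hydroxy-6-methyl-4-(triethylsilyloxy)hept-5-en-2-one | O[C@@H](C(C)=O)[C@@H](O[Si](CC)(CC)CC)/C=C(\C)CC[C@@H]1[C@@]2(C)CCC[C@@](C)(CO[Si](C(C)C)(C(C)C)C(C)C)[C@@H]2[C@@H](O[Si](CC)(CC)CC)C[C@@]1(C)O[Si](CC)(CC)CC
F12 | step 18 | (5S)-5-[(1S,2E)-4-[6α,8α-bis(triethylsilyloxy)-18-(triisopropylsilyloxy)driman-11-yl]-3-methyl-1-(triethylsilyloxy)but-2-enyl]-4-methylfuran-2(5H)-one | CC1=CC(=O)O[C@@H]1[C@@H](O[Si](CC)(CC)CC)/C=C(\C)CC[C@@H]1[C@@]2(C)CCC[C@@](C)(CO[Si](C(C)C)(C(C)C)C(C)C)[C@@H]2[C@@H](O[Si](CC)(CC)CC)C[C@@]1(C)O[Si](CC)(CC)CC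
A1 | alternative 1 | larixol, (13S)-labda-8(17),14-diene-6α,13-diol | C=C[C@@](C)(O)CC[C@@H]1[C@@]2(C)CCCC(C)(C)[C@@H]2[C@@H](O)CC1=C
A2 | alternative 1 | 6α-(diethylsilyloxy)-8α-(trimethylsilyloxy)-14,15-dinorlabdan-13-one ethylene ketal | CC1(CC[C@@H]2[C@@]3(C)CCCC(C)(C)[C@@H]3[C@@H](O[SiH](CC)CC)C[C@@]2(C)O[Si](C)(C)C)OCCO1
A3 | alternative 1 | 6α,18-bridged diethyl oxasilinane of the same ketal | CC1(CC[C@@H]2[C@@]3(C)CCC[C@@](C)(C[Si]4(CC)CC)[C@@H]3[C@@H](O4)C[C@@]2(C)O[Si](C)(C)C)OCCO1
A4 | alternative 2 | 9β-acetyl-9α-hydroxy hydrindene with the C5=C6 alkene, 18-benzyl ether (configuration at C9 as a chelated migration would require) | CC(=O)[C@@]1(O)CC=C2[C@](C)(COCc3ccccc3)CCC[C@]12C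
A5 | alternative 2 | 8α-hydroxy-8β-methyl-9-oxo Δ5-octalin, 18-benzyl ether | O=C1[C@@]2(C)CCC[C@@](C)(COCc3ccccc3)C2=CC[C@@]1(C)O
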